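To keep target clean of over-reaction product, set the bath by the partner dose that a target molecule faces.

- south-west: starting material 0.19 M; second substrate 1.00 equiv; solid reagent 0.900 equiv; temperature 110 °C; time 3.0 d
- east: starting material 0.19 M; second substrate 1.00 equiv; solid reagent 0.900 equiv; temperature 90 °C; time 3.0 d

* the flask with the highest share of target in all that became target or over-reaction product ("all alike" if they lie within 1.5 percentage points) (south-west / east / all alike)
* share of target in all that became target or over-reaction product, south-west
* share of target in all that became target or over-reaction product, east

- as a solid, counted per litre of solution: solid reagent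
- at 90 °C the constants are as listed, elsewhere as the activation energies and enthalpies make them
- at the start none of the solid reagent is in solution

    second substrate + partner ⇌ second product (K1 = 14 /M, k1 = 0.0019 /M/min, Ea1 = 91.0 kJ/mol, ΔH1 = −81.0 kJ/mol)
    starting material + partner ⇌ target (K2 = 2.8 /M, k2 = 0.0018 /M/min, Ea2 = 79.0 kJ/mol, ΔH2 = 45.0 kJ/mol)
    solid reagent ⇌ partner, rate k3*(cs3 - [partner]) while solid is left; crystals form when [partner] > cs3 (cs3 = 0.17 M, k3 = 0.0016 /min)
    partner + target → over-reaction product (k4 = 0.0061 /M/min, Ea4 = 86.0 kJ/mol)
    (constants at 90 °C)

Target is lost by partner + target → over-reaction product (k4 = 0.0061 /M/min, Ea4 = 86.0 kJ/mol). At a held partner concentration, this loss is pseudo-first-order in target. The solid reagent charge caps dissolved partner at cB = 0.171 M. With dissolution coefficient k3 and solubility cs3, dissolving at the initial rate k3·cs3 takes 0.437 d, shorter than the run of 3.0 d. So the run is long enough for that charge to enter solution.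

Reckoned at that cap, a target molecule has a lifetime τ = 1/(k4·cB), which is 0.666 d in east. This is a lower bound, since partner bound in other species stands below the cap. The dose D = k4·cB·t, the number of such lifetimes in a run, is 4.51 in east. Its activation energy Ea4 raises k4 by a factor of 4.42 in south-west, so D there is 19.9.

Now turn the question round. For south-west to give the higher share, its making of target would have to outrun that rise. Step 2 speeds up by 3.9, less than step 4. Charge and time match, so D in south-west over D in east is 4.41, a ratio that holds the factor on k4 and leaves real partner out. Step 4 gains on step 2 by a factor of 1.13. This reckoning gives no shares. It gives a direction: taking partner alike in both flasks, the estimate puts the odds ω, over-reaction product per target, about 4.41 times higher in south-west, and so east ahead.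

The forecast says east, with 11.5% in south-west and 34% in east, on the ground that “Target is reversibly formed, then drained irreversibly by the partner”. The simulation gives 12.2% in south-west and 34.0% in east, so east has the higher share.

Those shares mean ω = 7.21 in south-west and 1.94 in east, a ratio of 3.72. South-west carries D/ω = 2.76. Its neighbour is the same flask left until 8.0 d, which takes the dose to 53.1. At the same D/ω, the odds become 19.2 and the share of target 4.95%. The neighbour flask gives 4.51%.

Its constants are assumed; the result is computed.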